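**Retrosynthetic overview**
1. Numbering (biogenetic): ring C1–C14, with C14 the stereocentre and C1 the ring CH2 between C14 and the alkene C2=C3; C3' is the CH2OH carbon on C3; side chain C15–C20; C15' is the exocyclic =CH2 carbon on C15.
2. Target ⇐ desilylation, Corey–Winter olefination of a C15/C15' diol and desulfonylation of a macrocyclic γ-hydroxy sulfone.
3. Macrocycle (the only ring, closed in one step) ⇐ acyclic (14R,15R)-14,15-epoxy C1-sulfone: the C1 allylic sulfonyl carbanion opens the epoxide at C14 with inversion and forms C1–C14. This is the anionic, polarity-reversed copy of the C1→C14 cyclisation of geranylfarnesyl diphosphate presumed for this 14-membered sesterterpene skeleton.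
4. Enabling feature: C1 is allylic to the C2=C3 alkene, so it can carry PhSO2 and a carbanion; C14 bears the C15(=C15'H2) unit, so it maps onto the secondary carbon of a trisubstituted epoxy alcohol C14–C15(–C15'H2OH) whose C15/C15' diol later becomes the exocyclic alkene.
5. Epoxy sulfone ⇐ C8–C9 sulfone alkylation of an east fragment from nerol (brings the 10Z alkene; C14=C15 by Horner–Wadsworth–Emmons olefination) with a west allylic bromide from syn-carbocupration of a 4-silyloxybut-2-ynoate (sets C1/C3' cis) and SeO2 oxidation.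

Key step: step 17

Remark: configuration and geometries are taken as written in the SMILES (stereocentre R; CH2OH cis to C1 on the C2=C3 alkene; 6E; 10Z); TBDPS = tert-butyldiphenylsilyl, TBS = tert-butyldimethylsilyl, TES = triethylsilyl.

**Route**

Step 1
Reactants: 1 tert-butyl(diphenyl)(prop-2-yn-1-yloxy)silane
Product: 2 methyl 4-(TBDPS-oxy)but-2-ynoate
Conditions: n-BuLi, THF, −78 °C; then ClCO2Me, −78 → 0 °C
Reagents that add atoms: methyl chloroformate, COC(=O)Cl
Why: Deprotonation of the terminal alkyne and C-acylation of the lithium acetylide with the chloroformate (acetylide acylation) should give the ynoate cleanly, because the silyl ether is inert at −78 °C.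

Step 2
Reactants: 2 methyl 4-(TBDPS-oxy)but-2-ynoate; 3 5-bromo-2-methylpent-2-ene
Product: 5 methyl (2Z)-3-[(TBDPS-oxy)methyl]-7-methylocta-2,6-dienoate, via homoprenylmagnesium bromide 4 (not isolated)
Conditions: Mg, THF, rt (3 → 4); CuBr·SMe2 (1 equiv), THF, −78 °C; then 2, −78 °C; MeOH then aq. NH4Cl at −78 °C
Reagents that add atoms: none
Why: Syn-carbocupration (conjugate addition) of the homoprenylcopper reagent to the ynoate and protonation of the vinylcopper at −78 °C should place the ester and the CH2OTBDPS group cis (2Z), the geometry required between C1 and C3' of the target; no stereocentre is formed.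

Step 3
Reactants: 5 methyl (2Z)-3-[(TBDPS-oxy)methyl]-7-methylocta-2,6-dienoate
Product: 6 methyl (2Z,6E)-3-[(TBDPS-oxy)methyl]-8-hydroxy-7-methylocta-2,6-dienoate
Conditions: SeO2 (cat.), t-BuOOH, salicylic acid (cat.), CH2Cl2, rt
Reagents that add atoms: tert-butyl hydroperoxide, CC(C)(C)OO (terminal oxidant); selenium dioxide, O=[Se]=O (catalytic oxygen carrier)
Why: The SeO2/t-BuOOH allylic oxidation (Riley type: ene reaction, then [2,3]-sigmatropic shift) is selective for the (E)-methyl group of the electron-rich terminal prenyl unit and leaves the conjugated, electron-poor 2,3-alkene alone, giving the (E)-allylic alcohol at C8.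

Step 4
Reactants: 6 methyl (2Z,6E)-3-[(TBDPS-oxy)methyl]-8-hydroxy-7-methylocta-2,6-dienoate
Product: 7 methyl (2Z,6E)-8-bromo-3-[(TBDPS-oxy)methyl]-7-methylocta-2,6-dienoate
Conditions: CBr4, PPh3, CH2Cl2, 0 °C
Reagents that add atoms: carbon tetrabromide, BrC(Br)(Br)Br
Why: The Appel reaction converts the primary allylic alcohol into the bromide by SN2 displacement without allylic transposition at 0 °C; the enoate and the silyl ether are inert.

Step 5
Reactants: 8 triethyl phosphonoacetate; 3 5-bromo-2-methylpent-2-ene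
Product: 9 ethyl 2-(diethoxyphosphoryl)-6-methylhept-5-enoate
Conditions: NaH, DMSO, 0 → 60 °C (8 in excess)
Reagents that add atoms: none
Why: C-alkylation of the sodium enolate of the phosphonoacetate (in excess, to suppress dialkylation) with the primary bromide gives the α-branched Horner–Wadsworth–Emmons reagent.

Step 6
Reactants: 10 nerol [(2Z)-3,7-dimethylocta-2,6-dien-1-ol]
Product: 12 neryl phenyl sulfone [(2Z)-3,7-dimethylocta-2,6-dien-1-yl phenyl sulfone], via neryl bromide 11 (not isolated)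
Conditions: PBr3, Et2O, −10 °C; then PhSO2Na, DMF, rt
Reagents that add atoms: sodium benzenesulfinate, [Na+].[O-]S(=O)c1ccccc1
Why: PBr3 converts the allylic alcohol into neryl bromide with retention of the Z-alkene at low temperature, and SN2 S-alkylation of benzenesulfinate gives the allylic sulfone that supplies C9–C13 and the 10Z alkene.

Step 7
Reactants: 12 neryl phenyl sulfone
Product: 14 (4Z)-4-methyl-6-(phenylsulfonyl)hex-4-enal, via terminal epoxide 13 (not isolated)
Conditions: mCPBA, CH2Cl2, 0 °C; then H5IO6, THF/H2O, 0 °C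
Reagents that add atoms: mCPBA (3-chloroperoxybenzoic acid), OOC(=O)c1cccc(Cl)c1
Why: Prilezhaev epoxidation is selective for the electron-rich terminal alkene because the other alkene is deactivated by the allylic sulfonyl group, and periodic acid then opens the epoxide and cleaves the glycol (Malaprade-type cleavage) to the C14 aldehyde with loss of acetone.

Step 8
Reactants: 14 (4Z)-4-methyl-6-(phenylsulfonyl)hex-4-enal; 9 ethyl 2-(diethoxyphosphoryl)-6-methylhept-5-enoate
Product: 15 ethyl (2E,6Z)-6-methyl-2-(4-methylpent-3-en-1-yl)-8-(phenylsulfonyl)octa-2,6-dienoate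
Conditions: LiCl, DBU, MeCN, 0 °C → rt
Reagents that add atoms: none
Why: Horner–Wadsworth–Emmons olefination under Masamune–Roush conditions is mild enough not to deprotonate the allylic sulfone and should give mainly the (E)-enoate (ester trans to the C13 chain) through the reversible adduct; the minor (Z)-isomer is to be removed by chromatography.

Step 9
Reactants: 15 ethyl (2E,6Z)-6-methyl-2-(4-methylpent-3-en-1-yl)-8-(phenylsulfonyl)octa-2,6-dienoate
Product: 16 (2E,6Z)-6-methyl-2-(4-methylpent-3-en-1-yl)-8-(phenylsulfonyl)octa-2,6-dien-1-ol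
Conditions: DIBAL-H (i-Bu2AlH), CH2Cl2, −78 °C; Rochelle salt work-up
Reagents that add atoms: none
Why: DIBAL-H reduces the enoate by 1,2-hydride addition to the (E)-allylic alcohol without touching the sulfone or the alkenes at −78 °C.

Step 10
Reactants: 16 (2E,6Z)-6-methyl-2-(4-methylpent-3-en-1-yl)-8-(phenylsulfonyl)octa-2,6-dien-1-ol
Product: 17 TBS ether of 16 [(2E,6Z)-1-(TBS-oxy)-6-methyl-2-(4-methylpent-3-en-1-yl)-8-(phenylsulfonyl)octa-2,6-diene]
Conditions: TBSCl, imidazole, DMF, 0 °C → rt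
Reagents that add atoms: tert-butyldimethylsilyl chloride, CC(C)(C)[Si](C)(C)Cl
Why: Standard silylation protects the primary allylic alcohol, so that the next step needs one equivalent of base and the later ester reduction leaves a single free allylic alcohol.

Step 11
Reactants: 17 TBS ether of 16; 7 methyl (2Z,6E)-8-bromo-3-[(TBDPS-oxy)methyl]-7-methylocta-2,6-dienoate
Product: 18 methyl (2Z,6E,9RS,10Z,14E)-15-[(TBS-oxy)methyl]-3-[(TBDPS-oxy)methyl]-7,11,19-trimethyl-9-(phenylsulfonyl)icosa-2,6,10,14,18-pentaenoate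
Conditions: n-BuLi, THF, −78 °C; then 7, −78 → −40 °C
Reagents that add atoms: none
Why: Alkylation of the α-lithiated allylic sulfone with the primary allylic bromide (sulfone alkylation of the Julia type) is a fast SN2 reaction at −78 °C that forms C8–C9 with retention of all alkene geometries, while the β,β-disubstituted enoate is too hindered to compete; C9 forms as a racemic centre that is removed in step 12.

Step 12
Reactants: 18 methyl (2Z,6E,9RS,10Z,14E)-15-[(TBS-oxy)methyl]-3-[(TBDPS-oxy)methyl]-7,11,19-trimethyl-9-(phenylsulfonyl)icosa-2,6,10,14,18-pentaenoate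
Product: 19 (2Z,6E,10Z,14E)-15-[(TBS-oxy)methyl]-3-[(TBDPS-oxy)methyl]-7,11,19-trimethylicosa-2,6,10,14,18-pentaen-1-ol
Conditions: PdCl2(dppp) (5 mol %; dppp = 1,3-bis(diphenylphosphino)propane), LiBHEt3 (excess), THF, 0 °C → rt; aq. NH4Cl
Reagents that add atoms: none
Why: Palladium-catalysed reductive desulfonylation (π-allylpalladium intermediate, hydride delivered to the less substituted terminus C9) should remove the sulfone with retention of the position and Z-geometry of the 10,11-alkene, and the excess hydride reduces the methyl ester to the C1 allylic alcohol in the same operation.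

Step 13
Reactants: 19 (2Z,6E,10Z,14E)-15-[(TBS-oxy)methyl]-3-[(TBDPS-oxy)methyl]-7,11,19-trimethylicosa-2,6,10,14,18-pentaen-1-ol
Product: 21 [(2Z,6E,10Z,14E)-15-[(TBS-oxy)methyl]-3-[(TBDPS-oxy)methyl]-7,11,19-trimethylicosa-2,6,10,14,18-pentaen-1-yl] phenyl sulfone, via allylic mesylate 20 (not isolated)
Conditions: MsCl, Et3N, CH2Cl2, −30 °C; then PhSO2Na, n-Bu4NI (cat.), DMF, 0 °C → rt
Reagents that add atoms: sodium benzenesulfinate, [Na+].[O-]S(=O)c1ccccc1
Why: Mesylation of the primary allylic alcohol and SN2 S-alkylation of benzenesulfinate install the sulfone at C1 without allylic transposition, the bulky TBDPS ether on the cis CH2O group being a poor neighbouring group.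

Step 14
Reactants: 21 [(2Z,6E,10Z,14E)-15-[(TBS-oxy)methyl]-3-[(TBDPS-oxy)methyl]-7,11,19-trimethylicosa-2,6,10,14,18-pentaen-1-yl] phenyl sulfone
Product: 22 [(2Z,6E,10Z,14E)-15-(hydroxymethyl)-3-[(TBDPS-oxy)methyl]-7,11,19-trimethylicosa-2,6,10,14,18-pentaen-1-yl] phenyl sulfone
Conditions: CSA (cat.), MeOH/CH2Cl2, 0 °C
Reagents that add atoms: none
Why: Acid-catalysed methanolysis cleaves the primary TBS ether much faster than the TBDPS ether and unmasks the C15' allylic alcohol as the only free hydroxyl.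

Step 15
Reactants: 22 [(2Z,6E,10Z,14E)-15-(hydroxymethyl)-3-[(TBDPS-oxy)methyl]-7,11,19-trimethylicosa-2,6,10,14,18-pentaen-1-yl] phenyl sulfone
Product: 23 [(2Z,6E,10Z,14R,15R)-14,15-epoxy-15-(hydroxymethyl)-3-[(TBDPS-oxy)methyl]-7,11,19-trimethylicosa-2,6,10,18-tetraen-1-yl] phenyl sulfone
Conditions: Ti(OiPr)4 (cat.), D-(−)-diethyl tartrate, t-BuOOH, 4 Å molecular sieves, CH2Cl2, −20 °C
Reagents that add atoms: tert-butyl hydroperoxide, CC(C)(C)OO
Why: Katsuki–Sharpless asymmetric epoxidation acts only on the free allylic alcohol, and with D-(−)-diethyl tartrate the (E)-2,3-disubstituted allylic alcohol should be epoxidised on the face that gives the (14R,15R)-epoxy alcohol, which fixes the configuration later transferred to C14; the other four alkenes and the sulfone are inert.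

Step 16
Reactants: 23 [(2Z,6E,10Z,14R,15R)-14,15-epoxy-15-(hydroxymethyl)-3-[(TBDPS-oxy)methyl]-7,11,19-trimethylicosa-2,6,10,18-tetraen-1-yl] phenyl sulfone
Product: 24 [(2Z,6E,10Z,14R,15R)-14,15-epoxy-3-[(TBDPS-oxy)methyl]-15-[(TES-oxy)methyl]-7,11,19-trimethylicosa-2,6,10,18-tetraen-1-yl] phenyl sulfone
Conditions: Et3SiCl, imidazole, CH2Cl2, 0 °C
Reagents that add atoms: chlorotriethylsilane, CC[Si](Cl)(CC)CC
Why: Silylation under non-basic conditions protects the epoxy alcohol without deprotonating the sulfone or inducing Payne rearrangement.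

Step 17
Reactants: 24 [(2Z,6E,10Z,14R,15R)-14,15-epoxy-3-[(TBDPS-oxy)methyl]-15-[(TES-oxy)methyl]-7,11,19-trimethylicosa-2,6,10,18-tetraen-1-yl] phenyl sulfone
Product: 25 (2S)-2-[(1S,3Z,7E,11Z)-4-[(TBDPS-oxy)methyl]-8,12-dimethyl-2-(phenylsulfonyl)cyclotetradeca-3,7,11-trien-1-yl]-6-methyl-1-(TES-oxy)hept-5-en-2-ol (both epimers at the sulfonyl carbon)
Conditions: LiN(SiMe3)2 (1.2 equiv), THF, 0.005 M, −78 °C → rt (40 °C if conversion is slow); aq. NH4Cl
Reagents that add atoms: none
Why: LiN(SiMe3)2 removes a C1 proton to give the α-sulfonyl allylic carbanion, which attacks the epoxide intramolecularly at the secondary carbon C14 from the side opposite to the C–O bond (SN2), forming the C1–C14 bond and the 14-membered carbocycle in one operation. The closest known reaction type is the macrocyclisation of terminally epoxidised polyprenyl chains by sulfur-stabilised allylic carbanions to 14-membered cembrane-type rings, and the step is the polarity-reversed counterpart of the biosynthetic C1→C14 ring closure. The ring closes in the 14-exo-tet mode (the breaking epoxide C–O bond lies outside the new ring), the alternative attack at the quaternary C15 being sterically blocked. The new stereocentre C14 is controlled by the substrate: inversion at the (14R) epoxide carbon set in step 15 gives the configuration that is (R) in the target, while the sulfonyl carbon C1 forms as an inconsequential epimer mixture and C15 is kept only until step 21. The step needs α- rather than γ-attack of the allyl anion, cyclisation rather than oligomerisation, and no 1,4-elimination of the γ-silyloxy group; these should be secured by the sulfone (α-selective, geometrically stable 2,3-alkene), by high dilution, and by the poor leaving-group ability of a silanolate from a stabilised carbanion at or below room temperature. Migration of the TES group to the new tertiary alkoxide would be harmless, because step 19 removes it from either oxygen.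

Step 18
Reactants: 25 (2S)-2-[(1S,3Z,7E,11Z)-4-[(TBDPS-oxy)methyl]-8,12-dimethyl-2-(phenylsulfonyl)cyclotetradeca-3,7,11-trien-1-yl]-6-methyl-1-(TES-oxy)hept-5-en-2-ol
Product: 26 (2S)-2-[(1R,3Z,7E,11Z)-4-[(TBDPS-oxy)methyl]-8,12-dimethylcyclotetradeca-3,7,11-trien-1-yl]-6-methyl-1-(TES-oxy)hept-5-en-2-ol
Conditions: PdCl2(dppp) (10 mol %), LiBHEt3 (excess), THF, 0 °C; aq. NH4Cl
Reagents that add atoms: none
Why: Palladium-catalysed reductive desulfonylation with LiBHEt3 (hydride delivered to the secondary terminus C1 of the π-allylpalladium intermediate rather than to the fully substituted C3) should remove the sulfone with retention of the trisubstituted 2,3-alkene and its geometry, leaving C14 untouched.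

Step 19
Reactants: 26 (2S)-2-[(1R,3Z,7E,11Z)-4-[(TBDPS-oxy)methyl]-8,12-dimethylcyclotetradeca-3,7,11-trien-1-yl]-6-methyl-1-(TES-oxy)hept-5-en-2-ol
Product: 27 (2S)-2-[(1R,3Z,7E,11Z)-4-[(TBDPS-oxy)methyl]-8,12-dimethylcyclotetradeca-3,7,11-trien-1-yl]-6-methylhept-5-ene-1,2-diol
Conditions: PPTS, MeOH, rt
Reagents that add atoms: none
Why: PPTS-catalysed methanolysis removes the TES group from whichever oxygen carries it and leaves the TBDPS ether, giving the 1,2-diol.

Step 20
Reactants: 27 (2S)-2-[(1R,3Z,7E,11Z)-4-[(TBDPS-oxy)methyl]-8,12-dimethylcyclotetradeca-3,7,11-trien-1-yl]-6-methylhept-5-ene-1,2-diol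
Product: 28 (4S)-4-[(1R,3Z,7E,11Z)-4-[(TBDPS-oxy)methyl]-8,12-dimethylcyclotetradeca-3,7,11-trien-1-yl]-4-(4-methylpent-3-en-1-yl)-1,3-dioxolane-2-thione
Conditions: 1,1'-thiocarbonyldiimidazole, DMAP (cat.), toluene, 80 °C
Reagents that add atoms: 1,1'-thiocarbonyldiimidazole, S=C(n1ccnc1)n1ccnc1
Why: Thiocarbonylation of the primary hydroxyl followed by 5-exo ring closure of the tertiary hydroxyl gives the cyclic thionocarbonate (first half of the Corey–Winter olefination).

Step 21
Reactants: 28 (4S)-4-[(1R,3Z,7E,11Z)-4-[(TBDPS-oxy)methyl]-8,12-dimethylcyclotetradeca-3,7,11-trien-1-yl]-4-(4-methylpent-3-en-1-yl)-1,3-dioxolane-2-thione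
Product: 29 O-TBDPS ether of the target {tert-butyl[(1Z,4E,8Z,12R)-5,9-dimethyl-12-(6-methylhepta-1,5-dien-2-yl)cyclotetradeca-1(14),4,8-trien-1-yl]methoxydiphenylsilane}
Conditions: 1,3-dimethyl-2-phenyl-1,3,2-diazaphospholidine, THF, 40 °C
Reagents that add atoms: none
Why: Corey–Winter olefination with the diazaphospholidine thiophile (desulfurisation to the carbene, then cycloreversion with loss of CO2) converts the thionocarbonate regiospecifically into the exocyclic C15=C15' alkene at 40 °C, removing the C15 stereocentre and leaving C14 and the ring alkenes untouched.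

Step 22
Reactants: 29 O-TBDPS ether of the target
Product: 30 [(1Z,4E,8Z,12R)-5,9-dimethyl-12-(6-methylhepta-1,5-dien-2-yl)cyclotetradeca-1(14),4,8-trien-1-yl]methanol (CNP0217603.2)
Conditions: n-Bu4NF, THF, 0 °C → rt
Reagents that add atoms: none
Why: Fluoride-mediated desilylation releases the primary allylic alcohol under conditions that do not affect the ring triene, the exocyclic alkene or the stereocentre.

**Compound list**
1 | tert-butyl(diphenyl)(prop-2-yn-1-yloxy)silane | C#CCO[Si](c1ccccc1)(c1ccccc1)C(C)(C)C | starting material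
2 | methyl 4-(TBDPS-oxy)but-2-ynoate | COC(=O)C#CCO[Si](c1ccccc1)(c1ccccc1)C(C)(C)C | intermediate
3 | 5-bromo-2-methylpent-2-ene (homoprenyl bromide) | CC(C)=CCCBr | starting material
4 | homoprenylmagnesium bromide [(4-methylpent-3-en-1-yl)magnesium bromide] | CC(C)=CCC[Mg]Br | intermediate
5 | methyl (2Z)-3-[(TBDPS-oxy)methyl]-7-methylocta-2,6-dienoate | COC(=O)/C=C(\CO[Si](c1ccccc1)(c1ccccc1)C(C)(C)C)CCC=C(C)C | intermediate
6 | methyl (2Z,6E)-3-[(TBDPS-oxy)methyl]-8-hydroxy-7-methylocta-2,6-dienoate | COC(=O)/C=C(\CO[Si](c1ccccc1)(c1ccccc1)C(C)(C)C)CC/C=C(\C)CO | intermediate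
7 | methyl (2Z,6E)-8-bromo-3-[(TBDPS-oxy)methyl]-7-methylocta-2,6-dienoate | COC(=O)/C=C(\CO[Si](c1ccccc1)(c1ccccc1)C(C)(C)C)CC/C=C(\C)CBr | intermediate
8 | triethyl phosphonoacetate | CCOC(=O)CP(=O)(OCC)OCC | starting material
9 | ethyl 2-(diethoxyphosphoryl)-6-methylhept-5-enoate | CCOC(=O)C(CCC=C(C)C)P(=O)(OCC)OCC | intermediate
10 | nerol [(2Z)-3,7-dimethylocta-2,6-dien-1-ol] | CC(C)=CCC/C(C)=C\CO | starting material
11 | neryl bromide [(2Z)-1-bromo-3,7-dimethylocta-2,6-diene] | CC(C)=CCC/C(C)=C\CBr | intermediate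
12 | neryl phenyl sulfone [(2Z)-3,7-dimethylocta-2,6-dien-1-yl phenyl sulfone] | CC(C)=CCC/C(C)=C\CS(=O)(=O)c1ccccc1 | intermediate
13 | 2,2-dimethyl-3-[(3Z)-3-methyl-5-(phenylsulfonyl)pent-3-en-1-yl]oxirane (racemic) | CC1(C)OC1CC/C(C)=C\CS(=O)(=O)c1ccccc1 | intermediate
14 | (4Z)-4-methyl-6-(phenylsulfonyl)hex-4-enal | O=CCC/C(C)=C\CS(=O)(=O)c1ccccc1 | intermediate
15 | ethyl (2E,6Z)-6-methyl-2-(4-methylpent-3-en-1-yl)-8-(phenylsulfonyl)octa-2,6-dienoate | CCOC(=O)/C(CCC=C(C)C)=C/CC/C(C)=C\CS(=O)(=O)c1ccccc1 | intermediate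
16 | (2E,6Z)-6-methyl-2-(4-methylpent-3-en-1-yl)-8-(phenylsulfonyl)octa-2,6-dien-1-ol | OC/C(CCC=C(C)C)=C/CC/C(C)=C\CS(=O)(=O)c1ccccc1 | intermediate
17 | TBS ether of 16 | CC(C)(C)[Si](C)(C)OC/C(CCC=C(C)C)=C/CC/C(C)=C\CS(=O)(=O)c1ccccc1 | intermediate
18 | methyl (2Z,6E,9RS,10Z,14E)-15-[(TBS-oxy)methyl]-3-[(TBDPS-oxy)methyl]-7,11,19-trimethyl-9-(phenylsulfonyl)icosa-2,6,10,14,18-pentaenoate | COC(=O)/C=C(\CO[Si](c1ccccc1)(c1ccccc1)C(C)(C)C)CC/C=C(\C)CC(S(=O)(=O)c1ccccc1)/C=C(/C)CC/C=C(\CCC=C(C)C)CO[Si](C)(C)C(C)(C)C | intermediate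
19 | (2Z,6E,10Z,14E)-15-[(TBS-oxy)methyl]-3-[(TBDPS-oxy)methyl]-7,11,19-trimethylicosa-2,6,10,14,18-pentaen-1-ol | OC/C=C(\CO[Si](c1ccccc1)(c1ccccc1)C(C)(C)C)CC/C=C(\C)CC/C=C(/C)CC/C=C(\CCC=C(C)C)CO[Si](C)(C)C(C)(C)C | intermediate
20 | (2Z,6E,10Z,14E)-15-[(TBS-oxy)methyl]-3-[(TBDPS-oxy)methyl]-7,11,19-trimethylicosa-2,6,10,14,18-pentaen-1-yl methanesulfonate | CS(=O)(=O)OC/C=C(\CO[Si](c1ccccc1)(c1ccccc1)C(C)(C)C)CC/C=C(\C)CC/C=C(/C)CC/C=C(\CCC=C(C)C)CO[Si](C)(C)C(C)(C)C | intermediate
21 | [(2Z,6E,10Z,14E)-15-[(TBS-oxy)methyl]-3-[(TBDPS-oxy)methyl]-7,11,19-trimethylicosa-2,6,10,14,18-pentaen-1-yl] phenyl sulfone | O=S(=O)(c1ccccc1)C/C=C(\CO[Si](c1ccccc1)(c1ccccc1)C(C)(C)C)CC/C=C(\C)CC/C=C(/C)CC/C=C(\CCC=C(C)C)CO[Si](C)(C)C(C)(C)C | intermediate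
22 | [(2Z,6E,10Z,14E)-15-(hydroxymethyl)-3-[(TBDPS-oxy)methyl]-7,11,19-trimethylicosa-2,6,10,14,18-pentaen-1-yl] phenyl sulfone | O=S(=O)(c1ccccc1)C/C=C(\CO[Si](c1ccccc1)(c1ccccc1)C(C)(C)C)CC/C=C(\C)CC/C=C(/C)CC/C=C(\CCC=C(C)C)CO | intermediate
23 | [(2Z,6E,10Z,14R,15R)-14,15-epoxy-15-(hydroxymethyl)-3-[(TBDPS-oxy)methyl]-7,11,19-trimethylicosa-2,6,10,18-tetraen-1-yl] phenyl sulfone | O=S(=O)(c1ccccc1)C/C=C(\CO[Si](c1ccccc1)(c1ccccc1)C(C)(C)C)CC/C=C(\C)CC/C=C(/C)CC[C@H]1O[C@@]1(CO)CCC=C(C)C | intermediate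
24 | [(2Z,6E,10Z,14R,15R)-14,15-epoxy-3-[(TBDPS-oxy)methyl]-15-[(TES-oxy)methyl]-7,11,19-trimethylicosa-2,6,10,18-tetraen-1-yl] phenyl sulfone | O=S(=O)(c1ccccc1)C/C=C(\CO[Si](c1ccccc1)(c1ccccc1)C(C)(C)C)CC/C=C(\C)CC/C=C(/C)CC[C@H]1O[C@@]1(CO[Si](CC)(CC)CC)CCC=C(C)C | intermediate
25 | (2S)-2-[(1S,3Z,7E,11Z)-4-[(TBDPS-oxy)methyl]-8,12-dimethyl-2-(phenylsulfonyl)cyclotetradeca-3,7,11-trien-1-yl]-6-methyl-1-(TES-oxy)hept-5-en-2-ol (both epimers at the sulfonyl carbon) | CC(C)=CCC[C@@](O)(CO[Si](CC)(CC)CC)[C@H]1C(S(=O)(=O)c2ccccc2)/C=C(\CO[Si](c2ccccc2)(c2ccccc2)C(C)(C)C)CC/C=C(\C)CC/C=C(/C)CC1 | intermediate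
26 | (2S)-2-[(1R,3Z,7E,11Z)-4-[(TBDPS-oxy)methyl]-8,12-dimethylcyclotetradeca-3,7,11-trien-1-yl]-6-methyl-1-(TES-oxy)hept-5-en-2-ol | CC(C)=CCC[C@@](O)(CO[Si](CC)(CC)CC)[C@H]1C/C=C(\CO[Si](c2ccccc2)(c2ccccc2)C(C)(C)C)CC/C=C(\C)CC/C=C(/C)CC1 | intermediate
27 | (2S)-2-[(1R,3Z,7E,11Z)-4-[(TBDPS-oxy)methyl]-8,12-dimethylcyclotetradeca-3,7,11-trien-1-yl]-6-methylhept-5-ene-1,2-diol | CC(C)=CCC[C@@](O)(CO)[C@H]1C/C=C(\CO[Si](c2ccccc2)(c2ccccc2)C(C)(C)C)CC/C=C(\C)CC/C=C(/C)CC1 | intermediate
28 | (4S)-4-[(1R,3Z,7E,11Z)-4-[(TBDPS-oxy)methyl]-8,12-dimethylcyclotetradeca-3,7,11-trien-1-yl]-4-(4-methylpent-3-en-1-yl)-1,3-dioxolane-2-thione | CC(C)=CCC[C@@](O1)(COC1=S)[C@H]2C/C=C(\CO[Si](c3ccccc3)(c3ccccc3)C(C)(C)C)CC/C=C(\C)CC/C=C(/C)CC2 | intermediate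
29 | O-TBDPS ether of the target | C=C(CCC=C(C)C)[C@H]1C/C=C(\CO[Si](c2ccccc2)(c2ccccc2)C(C)(C)C)CC/C=C(\C)CC/C=C(/C)CC1 | intermediate
30 | [(1Z,4E,8Z,12R)-5,9-dimethyl-12-(6-methylhepta-1,5-dien-2-yl)cyclotetradeca-1(14),4,8-trien-1-yl]methanol (CNP0217603.2) | C=C(CCC=C(C)C)[C@H]1C/C=C(\CO)CC/C=C(\C)CC/C=C(/C)CC1 | target

**Totals and risks**
Total step count: 22. Longest linear sequence: 17 steps (nerol 10 → 30, steps 6–22); the west fragment (steps 1–4) joins at step 11 and the phosphonate (step 5) at step 8.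

Steps most likely to fail:

Step 17. The stabilised sulfonyl carbanion may open the hindered trisubstituted epoxide too slowly, so that oligomerisation or 1,4-elimination of the γ-silyloxy group competes with ring closure. The fallback closes the same bond with the far more nucleophilic α-phenylthio allylic carbanion, a known reaction type for exactly this kind of 14-membered closure. It sets out from 19: acetylation (Ac2O, pyridine, DMAP) gives the C1 acetate F1; CSA/MeOH removes the TBS group to give the C15' allylic alcohol F2; Katsuki–Sharpless epoxidation with D-(−)-diethyl tartrate gives the (14R,15R)-epoxy alcohol F3; Et3SiCl/imidazole gives the TES ether F4; K2CO3/MeOH at 0 °C frees the C1 allylic alcohol F5; (PhS)2/n-Bu3P converts it into the allylic phenyl sulfide F6; n-BuLi/DABCO in THF at −78 °C under high dilution closes the ring to the macrocyclic hydroxy sulfide F7; chemoselective S-oxidation ((n-Pr4N)RuO4 cat., N-methylmorpholine N-oxide, MeCN) returns to the route at 25.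

Step 18. Ionisation of the hindered, α-branched ring sulfone may be slow, and hydride delivery after syn–anti equilibration or at the wrong terminus of the π-allyl intermediate would move or isomerise the 2,3-alkene. The fallback is electron-transfer desulfonylation of 25 with sodium amalgam (Na(Hg), Na2HPO4, MeOH/THF, −20 °C), which avoids the π-allyl metal intermediate and leads directly to 26 without a new compound.

Step 8. The olefination with the α-branched phosphonate may be incompletely E-selective, and any (Z)-isomer carried into step 15 would give the opposite configuration at C14 and erode the enantiomeric purity. The fallback fixes the geometry by stereospecific cross-coupling. It sets out from 14: Wittig reaction with Ph3P=C(Br)CO2Et gives the (Z)-α-bromo enoate F8 (ester trans to the chain), and Suzuki–Miyaura coupling with the homoprenyl borane F9 (from 9-borabicyclo[3.3.1]nonane and 4-methylpenta-1,3-diene; PdCl2(dppf), AsPh3, Cs2CO3, DMF/THF/H2O, rt) replaces bromine with retention and returns to the route at 15.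

Further compounds
F1 | step 17 | (2Z,6E,10Z,14E)-15-[(TBS-oxy)methyl]-3-[(TBDPS-oxy)methyl]-7,11,19-trimethylicosa-2,6,10,14,18-pentaen-1-yl acetate | CC(=O)OC/C=C(\CO[Si](c1ccccc1)(c1ccccc1)C(C)(C)C)CC/C=C(\C)CC/C=C(/C)CC/C=C(\CCC=C(C)C)CO[Si](C)(C)C(C)(C)C
F2 | step 17 | (2Z,6E,10Z,14E)-15-(hydroxymethyl)-3-[(TBDPS-oxy)methyl]-7,11,19-trimethylicosa-2,6,10,14,18-pentaen-1-yl acetate | CC(=O)OC/C=C(\CO[Si](c1ccccc1)(c1ccccc1)C(C)(C)C)CC/C=C(\C)CC/C=C(/C)CC/C=C(\CCC=C(C)C)CO
F3 | step 17 | (2Z,6E,10Z,14R,15R)-14,15-epoxy-15-(hydroxymethyl)-3-[(TBDPS-oxy)methyl]-7,11,19-trimethylicosa-2,6,10,18-tetraen-1-yl acetate | CC(=O)OC/C=C(\CO[Si](c1ccccc1)(c1ccccc1)C(C)(C)C)CC/C=C(\C)CC/C=C(/C)CC[C@H]1O[C@@]1(CO)CCC=C(C)C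
F4 | step 17 | (2Z,6E,10Z,14R,15R)-14,15-epoxy-3-[(TBDPS-oxy)methyl]-15-[(TES-oxy)methyl]-7,11,19-trimethylicosa-2,6,10,18-tetraen-1-yl acetate | CC(=O)OC/C=C(\CO[Si](c1ccccc1)(c1ccccc1)C(C)(C)C)CC/C=C(\C)CC/C=C(/C)CC[C@H]1O[C@@]1(CO[Si](CC)(CC)CC)CCC=C(C)C
F5 | step 17 | (2Z,6E,10Z,14R,15R)-14,15-epoxy-3-[(TBDPS-oxy)methyl]-15-[(TES-oxy)methyl]-7,11,19-trimethylicosa-2,6,10,18-tetraen-1-ol | OC/C=C(\CO[Si](c1ccccc1)(c1ccccc1)C(C)(C)C)CC/C=C(\C)CC/C=C(/C)CC[C@H]1O[C@@]1(CO[Si](CC)(CC)CC)CCC=C(C)C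
F6 | step 17 | [(2Z,6E,10Z,14R,15R)-14,15-epoxy-3-[(TBDPS-oxy)methyl]-15-[(TES-oxy)methyl]-7,11,19-trimethylicosa-2,6,10,18-tetraen-1-yl] phenyl sulfide | c1ccccc1SC/C=C(\CO[Si](c1ccccc1)(c1ccccc1)C(C)(C)C)CC/C=C(\C)CC/C=C(/C)CC[C@H]1O[C@@]1(CO[Si](CC)(CC)CC)CCC=C(C)C
F7 | step 17 | (2S)-2-[(1S,3Z,7E,11Z)-4-[(TBDPS-oxy)methyl]-8,12-dimethyl-2-(phenylsulfanyl)cyclotetradeca-3,7,11-trien-1-yl]-6-methyl-1-(TES-oxy)hept-5-en-2-ol (both epimers at the sulfur-bearing carbon) | CC(C)=CCC[C@@](O)(CO[Si](CC)(CC)CC)[C@H]1C(Sc2ccccc2)/C=C(\CO[Si](c2ccccc2)(c2ccccc2)C(C)(C)C)CC/C=C(\C)CC/C=C(/C)CC1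
F0 | step 18 | none | none
F8 | step 8 | ethyl (2Z,6Z)-2-bromo-6-methyl-8-(phenylsulfonyl)octa-2,6-dienoate | CCOC(=O)/C(Br)=C/CC/C(C)=C\CS(=O)(=O)c1ccccc1
F9 | step 8 | 9-(4-methylpent-3-en-1-yl)-9-borabicyclo[3.3.1]nonane | CC(C)=CCCB1C2CCCC1CCC2
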